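The oxolane ring (O1, C2, C3, C4, C5) is cut at C2–C3. O1 and the oxygen of the C3 hydroxymethyl group stand 1,3 to each other around C2, so both can be the oxygens of one aryl acetal whose carbon is C2. The precursor is therefore a seven-membered dienyl acetal, a 2-aryl-6-(arylmethylidene)-6,7-dihydro-1,3-dioxepine. A chiral silylium Lewis acid opens it to an oxocarbenium/dienol ether pair that recloses through carbon. In one operation the seven-membered ring contracts to the oxolane, C2–C3 is formed, both stereocentres are set and the C3 formyl group (reduced in the same flask) appears, with the C4 arylmethylidene already in place.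

Key step: step 5

Remark: the target is read as (2R,3S,4Z), that is 2,3-trans with the aryl group of the arylmethylidene cis to C5H2. Ar stands for 4-[(tert-butyldimethylsilyl)oxy]-3-methoxyphenyl and Ar-methylidene for ArCH= throughout.

Step 1
Reactants: 1 but-2-yne-1,4-diol
Product: 2 (E)-2-(tributylstannyl)but-2-ene-1,4-diol (the two CH2OH groups cis)
Conditions: Bu3SnH, PdCl2(PPh3)2 (1 mol %), THF, rt
Reagents that add atoms: tributyltin hydride, CCCC[SnH](CCCC)CCCC
Why: Palladium-catalysed hydrostannation adds Sn–H syn across the symmetrical alkyne, so there is no regiochemical question and the two CH2OH groups end up cis, as a seven-membered acetal requires.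

Step 2
Reactants: 2 (E)-2-(tributylstannyl)but-2-ene-1,4-diol; 3 4-[(tert-butyldimethylsilyl)oxy]-3-methoxybenzaldehyde
Product: 4 2-Ar-5-(tributylstannyl)-4,7-dihydro-1,3-dioxepine (racemic at C2)
Conditions: PPTS (10 mol %), benzene, reflux, Dean–Stark trap
Reagents that add atoms: none
Why: Acid-catalysed acetalisation of a cis-but-2-ene-1,4-diol with an aryl aldehyde under water removal should give the 4,7-dihydro-1,3-dioxepine, and the racemic acetal centre is of no consequence because it is planarised in step 5.

Step 3
Reactants: 4 2-Ar-5-(tributylstannyl)-4,7-dihydro-1,3-dioxepine; 3 4-[(tert-butyldimethylsilyl)oxy]-3-methoxybenzaldehyde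
Product: 7 tert-butyl [Ar(2-Ar-4,7-dihydro-1,3-dioxepin-5-yl)methyl] carbonate (diastereomer mixture), via 2-Ar-4,7-dihydro-1,3-dioxepin-5-yllithium 5 (not isolated), via lithium Ar(2-Ar-4,7-dihydro-1,3-dioxepin-5-yl)methoxide 6 (not isolated)
Conditions: n-BuLi, THF, −78 °C; then 3, −78 °C; then Boc2O, −78 to 0 °C
Reagents that add atoms: di-tert-butyl dicarbonate, CC(C)(C)OC(=O)OC(=O)OC(C)(C)C
Why: Tin–lithium exchange gives the alkenyllithium (β-elimination would need a seven-membered cyclic allene), which adds 1,2 to the aldehyde, and O-acylation of the alkoxide by Boc2O gives the allylic carbonate, whose carbinol stereocentre is destroyed in step 4.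

Step 4
Reactants: 7 tert-butyl [Ar(2-Ar-4,7-dihydro-1,3-dioxepin-5-yl)methyl] carbonate
Product: 8 (6Z)-2-Ar-6-(Ar-methylidene)-6,7-dihydro-1,3-dioxepine (dienyl acetal, racemic at C2)
Conditions: Pd(PPh3)4 (5 mol %), THF, 60 °C
Reagents that add atoms: none
Why: Tsuji–Trost-type ionisation by zerovalent palladium gives a 1-aryl-2-substituted π-allyl complex and β-hydride elimination from the ring OCH2 next to the allyl terminus (the only β-hydrogens) gives the conjugated dienyl acetal, a palladium-catalysed 1,4-elimination of an allylic carbonate; the aryl group is expected to sit syn in the π-allyl complex, which places it cis to the remaining ring CH2O carbon (6Z).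

Step 5
Reactants: 8 (6Z)-2-Ar-6-(Ar-methylidene)-6,7-dihydro-1,3-dioxepine
Product: 11 [(2R,3S,4Z)-2-Ar-4-(Ar-methylidene)oxolan-3-yl]methanol, via oxocarbenium silyl dienol ether ion 9 (not isolated), via (2R,3R,4Z)-2-Ar-4-(Ar-methylidene)oxolane-3-carbaldehyde 10 (not isolated)
Conditions: chiral IDPi acid (BINOL-derived imidodiphosphorimidate, 3 mol %), allyltrimethylsilane (10 mol %), CH2Cl2, −78 to −40 °C; then NaBH4, EtOH, −78 to 0 °C
Reagents that add atoms: none
Why: Proposed new method: the silylium imidodiphosphorimidate formed in the flask from the IDPi acid and allyltrimethylsilane should silylate the enol-ether oxygen of 8 and cleave its bond to C2, giving ion pair 9, which recloses through the enol α-carbon onto C2 (Mukaiyama-type aldol, an oxygen-to-carbon [1,3] shift) and passes the silyl group on, so the seven-membered acetal contracts to the oxolane; the closest known reaction is the silyl triflate-promoted [1,3] ring contraction of 2-aryl-4,5-dihydro-1,3-dioxepines to 2-aryl-tetrahydrofuran-3-carbaldehydes, here with triflate replaced by a confined chiral anion as in counteranion-directed asymmetric Mukaiyama aldol catalysis. The oxolane closes by attack of the enol α-carbon, whose C=C bond stays outside the new ring (enol-exo), on the oxocarbenium carbon, whose C=O+ bond lies inside it (5-endo-trig at the electrophile). C2 should be set by the chiral anion, which shields one face of the E-oxocarbenium in the contact ion pair (the catalyst antipode is chosen for 2R, and both enantiomers of 8 converge on the same achiral cation); C3, α to the formyl group, should settle trans to the C2 aryl group during the hold at −40 °C through the silyl dienol ether and kinetic α-protonation, following the cis-at-low-temperature, trans-after-warming behaviour of this rearrangement class. The step needs α- over γ-attack of the dienol ether, which is secured because γ-attack would require an endo closure at the aryl-bearing, hindered benzylidene carbon and would break the styrene conjugation, and cleavage of the other C2–O bond is reversible and unproductive because no carbon nucleophile sits on that side. The arylmethylidene geometry is not touched, and NaBH4 at low temperature traps the labile β,γ-unsaturated aldehyde 10 as alcohol 11 before the double bond can move into conjugation.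

Step 6
Reactants: 11 [(2R,3S,4Z)-2-Ar-4-(Ar-methylidene)oxolan-3-yl]methanol; 12 4-hydroxybenzoic acid
Product: 13 [(2R,3S,4Z)-2-Ar-4-(Ar-methylidene)oxolan-3-yl]methyl 4-hydroxybenzoate
Conditions: PPh3, DIAD, THF, 0 °C to rt
Reagents that add atoms: none
Why: In this Mitsunobu esterification the carboxylic acid, far more acidic than the phenol of 12, is the pronucleophile, so the primary alcohol is acylated chemoselectively without protecting that phenol, and no stereocentre is involved.

Step 7
Reactants: 13 [(2R,3S,4Z)-2-Ar-4-(Ar-methylidene)oxolan-3-yl]methyl 4-hydroxybenzoate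
Product: 14 [(2R,3S,4Z)-2-(4-hydroxy-3-methoxyphenyl)-4-[(4-hydroxy-3-methoxyphenyl)methylidene]oxolan-3-yl]methyl 4-hydroxybenzoate (target)
Conditions: Bu4NF, AcOH, THF, 0 °C
Reagents that add atoms: none
Why: Fluoride cleaves both aryl silyl ethers, and buffering with acetic acid keeps the medium non-basic so that the benzoate ester, both stereocentres and the alkene geometry should stay intact.

Compound list
1 | but-2-yne-1,4-diol | OCC#CCO | starting material
2 | (E)-2-(tributylstannyl)but-2-ene-1,4-diol | OC/C=C(\CO)[Sn](CCCC)(CCCC)CCCC | intermediate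
3 | 4-[(tert-butyldimethylsilyl)oxy]-3-methoxybenzaldehyde | COc1cc(C=O)ccc1O[Si](C)(C)C(C)(C)C | starting material
4 | 2-Ar-5-(tributylstannyl)-4,7-dihydro-1,3-dioxepine (racemic) | COc1cc(C2OCC=C([Sn](CCCC)(CCCC)CCCC)CO2)ccc1O[Si](C)(C)C(C)(C)C | intermediate
5 | 2-Ar-4,7-dihydro-1,3-dioxepin-5-yllithium (not isolated) | COc1cc(C2OCC=C([Li])CO2)ccc1O[Si](C)(C)C(C)(C)C | intermediate
6 | lithium Ar(2-Ar-4,7-dihydro-1,3-dioxepin-5-yl)methoxide (not isolated) | COc1cc(C2OCC=C(C(O[Li])c3ccc(O[Si](C)(C)C(C)(C)C)c(OC)c3)CO2)ccc1O[Si](C)(C)C(C)(C)C | intermediate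
7 | tert-butyl [Ar(2-Ar-4,7-dihydro-1,3-dioxepin-5-yl)methyl] carbonate (diastereomer mixture) | COc1cc(C2OCC=C(C(OC(=O)OC(C)(C)C)c3ccc(O[Si](C)(C)C(C)(C)C)c(OC)c3)CO2)ccc1O[Si](C)(C)C(C)(C)C | intermediate
8 | (6Z)-2-Ar-6-(Ar-methylidene)-6,7-dihydro-1,3-dioxepine (racemic at C2) | COc1cc(C2OC=C/C(=C/c3ccc(O[Si](C)(C)C(C)(C)C)c(OC)c3)CO2)ccc1O[Si](C)(C)C(C)(C)C | intermediate
9 | oxocarbenium ion tethered to its trimethylsilyl dienol ether, ion pair with the chiral anion (not isolated) | COc1cc(C=[O+]C/C(=C\c2ccc(O[Si](C)(C)C(C)(C)C)c(OC)c2)/C=C\O[Si](C)(C)C)ccc1O[Si](C)(C)C(C)(C)C | intermediate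
10 | (2R,3R,4Z)-2-Ar-4-(Ar-methylidene)oxolane-3-carbaldehyde (not isolated) | COc1cc(/C=C2\CO[C@@H](c3ccc(O[Si](C)(C)C(C)(C)C)c(OC)c3)[C@@H]2C=O)ccc1O[Si](C)(C)C(C)(C)C | intermediate
11 | [(2R,3S,4Z)-2-Ar-4-(Ar-methylidene)oxolan-3-yl]methanol | COc1cc(/C=C2\CO[C@@H](c3ccc(O[Si](C)(C)C(C)(C)C)c(OC)c3)[C@@H]2CO)ccc1O[Si](C)(C)C(C)(C)C | intermediate
12 | 4-hydroxybenzoic acid | OC(=O)c1ccc(O)cc1 | starting material
13 | [(2R,3S,4Z)-2-Ar-4-(Ar-methylidene)oxolan-3-yl]methyl 4-hydroxybenzoate | COc1cc(/C=C2\CO[C@@H](c3ccc(O[Si](C)(C)C(C)(C)C)c(OC)c3)[C@@H]2COC(=O)c2ccc(O)cc2)ccc1O[Si](C)(C)C(C)(C)C | intermediate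
14 | [(2R,3S,4Z)-2-(4-hydroxy-3-methoxyphenyl)-4-[(4-hydroxy-3-methoxyphenyl)methylidene]oxolan-3-yl]methyl 4-hydroxybenzoate | COc1cc(/C=C2\CO[C@@H](c3ccc(O)c(OC)c3)[C@@H]2COC(=O)c2ccc(O)cc2)ccc1O | target

Total step count: 7. Longest linear sequence: 7 steps (1 to 14); aldehyde 3 and acid 12 are bought.

Steps most likely to fail

Step 5 (Proposed new method). The chiral anion may discriminate the faces of the oxocarbenium ion poorly. The dienol ether may also react in part at its γ-carbon. The hold at −40 °C may leave C3 incompletely equilibrated or let the double bond drift into conjugation with the formyl group. The fallback uses known chemistry and sets out from 8. Trimethylsilyl triflate (10 mol %), CH2Cl2, −78 then −40 °C, followed by NaBH4 in EtOH, is the established racemic ring contraction of this acetal class. It should give the trans aldehyde 10 together with its enantiomer (2S,3S,4Z)-2-Ar-4-(Ar-methylidene)oxolane-3-carbaldehyde F1, and after reduction 11 together with its enantiomer [(2S,3R,4Z)-2-Ar-4-(Ar-methylidene)oxolan-3-yl]methanol F2. Enzymatic kinetic resolution follows (Burkholderia cepacia lipase, vinyl acetate, tert-butyl methyl ether, 30 °C). The lipase is selected by screening so that the antipode is acetylated to [(2S,3R,4Z)-2-Ar-4-(Ar-methylidene)oxolan-3-yl]methyl acetate F3 while the (2R,3S)-alcohol stays unreacted. After chromatographic separation the route is rejoined at 11.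

Step 4. The π-allylpalladium intermediate may be captured by tert-butoxide. It may also open the ring by β-alkoxide elimination, or scramble the olefin geometry through syn/anti exchange. The fallback replaces palladium by an ionic 1,4-elimination and sets out from lithium alkoxide 6. Quenching with MsCl at −78 °C in place of Boc2O gives Ar(2-Ar-4,7-dihydro-1,3-dioxepin-5-yl)methyl methanesulfonate F4, which is not isolated. DBU, −78 to 0 °C, should then remove a proton from the ring OCH2 through the aryl-stabilised allyl cation and give dienyl acetal 8 directly.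

Step 2. The vinyl–tin bond may be lost by protodestannylation under the acidic, hot acetalisation, or the electron-rich aldehyde may acetalise incompletely. The fallback moves to an acid-stable vinyl iodide and sets out from 2. I2 in CH2Cl2 at 0 °C (iododestannylation with retention) gives (E)-2-iodobut-2-ene-1,4-diol F5. Acetalisation with 3 (PPTS, benzene, Dean–Stark) gives 2-Ar-5-iodo-4,7-dihydro-1,3-dioxepine F6. Iodine–lithium exchange (t-BuLi, 2 equiv, THF, −78 °C) then gives alkenyllithium 5, where the route is rejoined.

Further compounds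
F1 | step 5 | (2S,3S,4Z)-2-Ar-4-(Ar-methylidene)oxolane-3-carbaldehyde (enantiomer of 10) | COc1cc(/C=C2\CO[C@H](c3ccc(O[Si](C)(C)C(C)(C)C)c(OC)c3)[C@H]2C=O)ccc1O[Si](C)(C)C(C)(C)C
F2 | step 5 | [(2S,3R,4Z)-2-Ar-4-(Ar-methylidene)oxolan-3-yl]methanol (enantiomer of 11) | COc1cc(/C=C2\CO[C@H](c3ccc(O[Si](C)(C)C(C)(C)C)c(OC)c3)[C@H]2CO)ccc1O[Si](C)(C)C(C)(C)C
F3 | step 5 | [(2S,3R,4Z)-2-Ar-4-(Ar-methylidene)oxolan-3-yl]methyl acetate | COc1cc(/C=C2\CO[C@H](c3ccc(O[Si](C)(C)C(C)(C)C)c(OC)c3)[C@H]2COC(C)=O)ccc1O[Si](C)(C)C(C)(C)C
F4 | step 4 | Ar(2-Ar-4,7-dihydro-1,3-dioxepin-5-yl)methyl methanesulfonate | COc1cc(C2OCC=C(C(OS(C)(=O)=O)c3ccc(O[Si](C)(C)C(C)(C)C)c(OC)c3)CO2)ccc1O[Si](C)(C)C(C)(C)C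
F5 | step 2 | (E)-2-iodobut-2-ene-1,4-diol | OC/C=C(\CO)I
F6 | step 2 | 2-Ar-5-iodo-4,7-dihydro-1,3-dioxepine | COc1cc(C2OCC=C(I)CO2)ccc1O[Si](C)(C)C(C)(C)C
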